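Numbering: naphthalene C1 carries the 4-hydroxyphenyl group, C2 and C3 carry the two 2,4-dihydroxybenzoyl groups, and C4 is CH. Ring B is C1-C4/C4a/C8a; ring A is C4a-C8a with the 6,7-diol.
Enabling feature: the carbonyls on C2 and C3 form a 1,4-diketone array O=C-C2=C3-C=O, so C2 is the beta carbon of the enone built from C2=C3 and the C3 aroyl carbonyl. C2 and the aroyl carbon are both acceptor carbons, and they are joined by polarity reversal of an aldehyde (carbene-generated acyl anion).
Retrosynthetic cuts: the seven O-CH3 bonds; then C2-C(=O) and C1-C2 in one operation, which opens ring B to a Morita-Baylis-Hillman acetate plus 2,4-dimethoxybenzaldehyde; then C3-C4 (keto aldehyde + aryl vinyl ketone); then C8a-C1 (aryllithium + Weinreb amide) and the vinyl-carbonyl bond (the same aldehyde + vinyl Grignard reagent).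
Forward order: ring A and the three outer arenes are bought. Ring B is the only ring made, and it is closed and aromatized in the flask in which the last aroyl group is attached. The C4 acetate and the C1 ketone set the oxidation level, so loss of AcOH and H2O gives the arene without an oxidant.
Stereochemistry: the target has no stereocentre. The carbinol centre of 9, 11 and 12 is racemic and is erased later.

Key step: step 7

Assumption: the target is treated as achiral (no stereocentre, no configurationally stable axis), and all seven phenols are carried as methyl ethers until the last step.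

Step 1
Reactants: 1 2-bromo-4,5-dimethoxybenzaldehyde
Product: 2 2-(2-bromo-4,5-dimethoxyphenyl)-1,3-dioxolane
Conditions: ethylene glycol (3 equiv), p-toluenesulfonic acid monohydrate (5 mol %), toluene, Dean-Stark trap, reflux
Reagents that add atoms: ethylene glycol, OCCO
Why: Acid-catalysed acetalization with azeotropic removal of water masks the formyl group against the organolithium chemistry of step 2.

Step 2
Reactants: 2 2-(2-bromo-4,5-dimethoxyphenyl)-1,3-dioxolane; 3 N,4-dimethoxy-N-methylbenzamide
Product: 6 2-(4-methoxybenzoyl)-4,5-dimethoxybenzaldehyde, via aryllithium 4 (not isolated), via keto acetal 5 (not isolated)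
Conditions: n-BuLi (1.05 equiv), THF, -78 °C; then 3, -78 → 0 °C; then 2 M aq HCl, THF, rt
Reagents that add atoms: water, O
Why: Bromine-lithium exchange outruns any attack on the dioxolane, the aryllithium is acylated only once because the chelated tetrahedral adduct holds until the quench (Weinreb ketone synthesis), and the aqueous acid of the quench hydrolyses the acetal.

Step 3
Reactants: 7 2,4-dimethoxybenzaldehyde; 8 vinylmagnesium bromide
Product: 9 1-(2,4-dimethoxyphenyl)prop-2-en-1-ol (racemic)
Conditions: THF, 0 °C; then H2O
Reagents that add atoms: none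
Why: Grignard 1,2-addition to an aromatic aldehyde, in which the new carbinol centre is racemic and is removed in step 4.

Step 4
Reactants: 9 1-(2,4-dimethoxyphenyl)prop-2-en-1-ol
Product: 10 1-(2,4-dimethoxyphenyl)prop-2-en-1-one
Conditions: 2-iodoxybenzoic acid (IBX, 1.5 equiv), EtOAc, 75 °C; product stored cold and used promptly
Reagents that add atoms: none
Why: IBX oxidation of a benzylic allylic alcohol runs under neutral conditions that spare both the ionizable electron-rich carbinol and the polymerizable aryl vinyl ketone.

Step 5
Reactants: 6 2-(4-methoxybenzoyl)-4,5-dimethoxybenzaldehyde; 10 1-(2,4-dimethoxyphenyl)prop-2-en-1-one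
Product: 11 1-(2,4-dimethoxyphenyl)-2-{hydroxy[2-(4-methoxybenzoyl)-4,5-dimethoxyphenyl]methyl}prop-2-en-1-one (racemic)
Conditions: DABCO (1,4-diazabicyclo[2.2.2]octane, 0.5 equiv), DMF, 0 °C → rt, 10 (1.5 equiv) added slowly
Reagents that add atoms: none
Why: Morita-Baylis-Hillman reaction, in which the amine-enone zwitterion adds to the formyl group (far more electrophilic than the doubly aryl-conjugated ketone) to form C3-C4, loss of the amine restores the methylene, and the racemic carbinol centre is erased in step 7.

Step 6
Reactants: 11 1-(2,4-dimethoxyphenyl)-2-{hydroxy[2-(4-methoxybenzoyl)-4,5-dimethoxyphenyl]methyl}prop-2-en-1-one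
Product: 12 2-(2,4-dimethoxybenzoyl)-1-[2-(4-methoxybenzoyl)-4,5-dimethoxyphenyl]allyl acetate (racemic)
Conditions: Ac2O (1.5 equiv), pyridine (3 equiv), 4-(dimethylamino)pyridine (5 mol %), CH2Cl2, 0 °C
Reagents that add atoms: acetic anhydride, CC(=O)OC(C)=O
Why: Standard O-acetylation of a Morita-Baylis-Hillman alcohol from its open hydroxy ketone form, kept cold and free of acid so that neither allylic transposition of the acetate nor dehydration of the lactol tautomer to an isobenzofuran sets in.

Step 7
Reactants: 12 2-(2,4-dimethoxybenzoyl)-1-[2-(4-methoxybenzoyl)-4,5-dimethoxyphenyl]allyl acetate; 7 2,4-dimethoxybenzaldehyde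
Product: 15 [6,7-dimethoxy-1-(4-methoxyphenyl)naphthalene-2,3-diyl]bis[(2,4-dimethoxyphenyl)methanone], via benzylidene diketone 13 (not isolated), via cyclic aldol 14 (not isolated)
Conditions: 7 (1.3 equiv), 3-ethyl-5-(2-hydroxyethyl)-4-methylthiazolium bromide (20 mol %), DBU (1,8-diazabicyclo[5.4.0]undec-7-ene, 2.5 equiv), 4 Å molecular sieves, 1,4-dioxane, rt → 80 °C
Reagents that add atoms: none
Why: Proposed new method: the thiazol-2-ylidene released by DBU turns aldehyde 7 into its Breslow intermediate, whose nucleophilic former carbonyl carbon adds to the free CH2 terminus of the acrylophenone unit of 12 (the future C2, beta to the C3 aroyl carbonyl), the enolate expels the C4 acetate by E1cB, and collapse of the carbinol releases the carbene and gives 13. DBU then deprotonates the C2 methylene of 13, which is activated by its own ketone and by the C3=C4 bond, and the enolate carbon attacks the ortho diaryl ketone carbon C1 in a 6-(enolexo)-exo-trig aldol closure of ring B to 14, from which loss of water is driven by aromatization to 15. The closest known reaction types are the intermolecular Stetter reaction of aromatic aldehydes with aryl vinyl ketones and the domino SN2'/ring closure/aromatization of Morita-Baylis-Hillman acetates of ortho-functionalized benzaldehydes with stabilized carbanions, and the new element is a catalytically generated acyl anion in the role of that carbanion. No stereocentre survives, since the centre of 12 is lost in the elimination and the two centres of 14 in the dehydration, so nothing has to control them. The step needs attack at CH2 and not at C4 or at the ketones, which the unhindered terminal acceptor carbon secures against the secondary C4 shielded by the ortho aroyl group, and it needs the ring A aryl group cis to the CH2 across C3=C4, which is the favoured (E) geometry and is in any case equilibrated through the delocalized C2 anion. Donor selectivity is secured because 12 carries no formyl group, so that only 7 can become the acyl anion, and self-benzoin formation of the electron-rich ortho-substituted 7 is reversible.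

Step 8
Reactants: 15 [6,7-dimethoxy-1-(4-methoxyphenyl)naphthalene-2,3-diyl]bis[(2,4-dimethoxyphenyl)methanone]
Product: 16 [6,7-dihydroxy-1-(4-hydroxyphenyl)naphthalene-2,3-diyl]bis[(2,4-dihydroxyphenyl)methanone] (CNP0304576.0)
Conditions: BBr3 (15 equiv), CH2Cl2, -78 °C → rt; then H2O, 0 °C, work-up under argon
Reagents that add atoms: none
Why: Lewis-acid cleavage of aryl methyl ethers with BBr3 should remove all seven methyl groups, the two ortho to the carbonyls fastest through chelation, while the diaryl ketones and the naphthalene core are inert to the reagent.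

Compound list
1 | 2-bromo-4,5-dimethoxybenzaldehyde | COc1cc(Br)c(C=O)cc1OC | starting material
2 | 2-(2-bromo-4,5-dimethoxyphenyl)-1,3-dioxolane | COc1cc(Br)c(cc1OC)C1OCCO1 | intermediate
3 | N,4-dimethoxy-N-methylbenzamide | COc1ccc(cc1)C(=O)N(C)OC | starting material
4 | [2-(1,3-dioxolan-2-yl)-4,5-dimethoxyphenyl]lithium | COc1cc([Li])c(cc1OC)C1OCCO1 | intermediate
5 | [2-(1,3-dioxolan-2-yl)-4,5-dimethoxyphenyl](4-methoxyphenyl)methanone | COc1ccc(cc1)C(=O)c1cc(OC)c(OC)cc1C1OCCO1 | intermediate
6 | 2-(4-methoxybenzoyl)-4,5-dimethoxybenzaldehyde | COc1ccc(cc1)C(=O)c1cc(OC)c(OC)cc1C=O | intermediate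
7 | 2,4-dimethoxybenzaldehyde | COc1ccc(C=O)c(OC)c1 | starting material
8 | vinylmagnesium bromide | C=C[Mg]Br | starting material
9 | 1-(2,4-dimethoxyphenyl)prop-2-en-1-ol (racemic) | COc1ccc(C(O)C=C)c(OC)c1 | intermediate
10 | 1-(2,4-dimethoxyphenyl)prop-2-en-1-one | COc1ccc(C(=O)C=C)c(OC)c1 | intermediate
11 | 1-(2,4-dimethoxyphenyl)-2-{hydroxy[2-(4-methoxybenzoyl)-4,5-dimethoxyphenyl]methyl}prop-2-en-1-one (racemic) | COc1ccc(cc1)C(=O)c1cc(OC)c(OC)cc1C(O)C(=C)C(=O)c1ccc(OC)cc1OC | intermediate
12 | 2-(2,4-dimethoxybenzoyl)-1-[2-(4-methoxybenzoyl)-4,5-dimethoxyphenyl]allyl acetate (racemic) | COc1ccc(cc1)C(=O)c1cc(OC)c(OC)cc1C(OC(C)=O)C(=C)C(=O)c1ccc(OC)cc1OC | intermediate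
13 | (E)-2-[2-(4-methoxybenzoyl)-4,5-dimethoxybenzylidene]-1,4-bis(2,4-dimethoxyphenyl)butane-1,4-dione | COc1ccc(cc1)C(=O)c1cc(OC)c(OC)cc1/C=C(\CC(=O)c1ccc(OC)cc1OC)C(=O)c1ccc(OC)cc1OC | intermediate
14 | [1-hydroxy-6,7-dimethoxy-1-(4-methoxyphenyl)-1,2-dihydronaphthalene-2,3-diyl]bis[(2,4-dimethoxyphenyl)methanone] (racemic, diastereomer mixture) | COc1ccc(cc1)C1(O)C(C(=O)c2ccc(OC)cc2OC)C(C(=O)c2ccc(OC)cc2OC)=Cc2cc(OC)c(OC)cc12 | intermediate
15 | [6,7-dimethoxy-1-(4-methoxyphenyl)naphthalene-2,3-diyl]bis[(2,4-dimethoxyphenyl)methanone] | COc1ccc(cc1)-c1c(C(=O)c2ccc(OC)cc2OC)c(C(=O)c2ccc(OC)cc2OC)cc2cc(OC)c(OC)cc12 | intermediate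
16 | [6,7-dihydroxy-1-(4-hydroxyphenyl)naphthalene-2,3-diyl]bis[(2,4-dihydroxyphenyl)methanone] | O=C(c1ccc(O)cc1O)c1cc2cc(O)c(O)cc2c(-c2ccc(O)cc2)c1C(=O)c1ccc(O)cc1O | target

Total step count: 8. Longest linear sequence: 6 steps (steps 1, 2, 5, 6, 7, 8 from 1; the branch through steps 3 and 4 from 7 is equally long).

Steps most likely to fail

Step 7. Three processes could defeat the cascade:
- The carbene may be consumed by irreversible allylation with 12.
- The acyl group may be delivered to C4 through a double SN2' sequence.
- The electron-rich benzylic acetate may ionize and be captured by the oxygen of the ortho ketone before the acyl anion arrives.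

The fallback uses known chemistry and makes the same C2-C(=O) bond before ring B exists. It sets out from 7, 10 and 6. A classical Stetter reaction of 7 with 10 (3-ethyl-5-(2-hydroxyethyl)-4-methylthiazolium bromide, Et3N, EtOH, reflux) should give the symmetrical 1,4-bis(2,4-dimethoxyphenyl)butane-1,4-dione F1. A twofold aldol condensation of this diketone with keto aldehyde 6 (NaOEt, EtOH, reflux) follows the established route from ortho-dicarbonyl arenes and 1,4-diketones to 2,3-diacylnaphthalenes. The symmetry of the diketone removes any regiochemical question. The fallback comes back to the route at 15.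

Step 5. Addition to the hindered, electron-rich aldehyde may be slow, while the vinyl ketone is lost to self-dimerization or to double addition. The fallback sets out from 6 and 10 and replaces the catalytic cycle with a stoichiometric tandem Michael-aldol sequence.
- Lithium benzenethiolate (PhSH, n-BuLi, THF, -78 °C) adds to 10, and the lithium enolate is trapped by 6. This should give 1-(2,4-dimethoxyphenyl)-3-hydroxy-3-[2-(4-methoxybenzoyl)-4,5-dimethoxyphenyl]-2-[(phenylsulfanyl)methyl]propan-1-one F2.
- Oxidation with mCPBA (1 equiv, CH2Cl2, -78 °C) should give the corresponding sulfoxide, 1-(2,4-dimethoxyphenyl)-3-hydroxy-3-[2-(4-methoxybenzoyl)-4,5-dimethoxyphenyl]-2-[(phenylsulfinyl)methyl]propan-1-one F3.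
- Thermal syn-elimination (toluene, CaCO3, 100 °C) can only remove the C3 hydrogen. The fallback comes back to the route at 11.

Step 8. Cleavage of the seven ethers may stop short, a freed ortho-phenol may close onto the neighbouring carbonyl under strong Lewis acid, or the catechol may be oxidized during work-up. The fallback sets out from 15 and splits the task between two mechanisms.
- Chelation-directed cleavage with BCl3 (CH2Cl2, -78 → 0 °C) should remove only the two methyl groups ortho to the carbonyls. The product would be [6,7-dimethoxy-1-(4-methoxyphenyl)naphthalene-2,3-diyl]bis[(2-hydroxy-4-methoxyphenyl)methanone] F4.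
- The remaining five ethers are then cleaved by SN2 attack of sodium ethanethiolate (NaSEt, DMF, 130 °C, argon), followed by acidification. The fallback comes back to the route at 16.

Further compounds
F1 | step 7 | 1,4-bis(2,4-dimethoxyphenyl)butane-1,4-dione | COc1ccc(C(=O)CCC(=O)c2ccc(OC)cc2OC)c(OC)c1
F2 | step 5 | 1-(2,4-dimethoxyphenyl)-3-hydroxy-3-[2-(4-methoxybenzoyl)-4,5-dimethoxyphenyl]-2-[(phenylsulfanyl)methyl]propan-1-one (diastereomer mixture, racemic) | COc1ccc(cc1)C(=O)c1cc(OC)c(OC)cc1C(O)C(CSc1ccccc1)C(=O)c1ccc(OC)cc1OC
F3 | step 5 | 1-(2,4-dimethoxyphenyl)-3-hydroxy-3-[2-(4-methoxybenzoyl)-4,5-dimethoxyphenyl]-2-[(phenylsulfinyl)methyl]propan-1-one (diastereomer mixture, racemic) | COc1ccc(cc1)C(=O)c1cc(OC)c(OC)cc1C(O)C(CS(=O)c1ccccc1)C(=O)c1ccc(OC)cc1OC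
F4 | step 8 | [6,7-dimethoxy-1-(4-methoxyphenyl)naphthalene-2,3-diyl]bis[(2-hydroxy-4-methoxyphenyl)methanone] | COc1ccc(cc1)-c1c(C(=O)c2ccc(OC)cc2O)c(C(=O)c2ccc(OC)cc2O)cc2cc(OC)c(OC)cc12
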